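- In micromoles per litre, 0.25 µM of free catalyst meets 0.062 µM of impurity, and the two are lost one for one. The impurity is therefore the limiting reagent of that step and takes about a quarter of the catalyst. This leaves 0.188 µM, the working catalyst: the free catalyst charged minus the impurity charged.

all flasks: free catalyst 0.25 µM; impurity 0.062 µM; time 1.0 min
- ash: starting material 0.50 mM (fed, over 40 s); second substrate 0.500 mM; all else is in the flask from the start; the feed brings no volume worth counting
- birch: starting material 0.50 mM; second substrate 0.500 mM; everything together at the start
- alder: starting material 0.50 mM; second substrate 0.500 mM (fed, over 40 s); all else is in the flask from the start; the feed brings no volume worth counting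

    starting material + free catalyst ⇌ catalyst intermediate A (K1 = 1700 L mol⁻¹, k1 = 83000 L mol⁻¹ s⁻¹)
    catalyst intermediate A → free catalyst + target (k2 = 70 s⁻¹)
    second substrate + free catalyst ⇌ catalyst intermediate B (K3 = 2.0 × 10⁵ L mol⁻¹, k3 = 1.8 × 10⁵ L mol⁻¹ s⁻¹)
    catalyst intermediate B → free catalyst + second product (k4 = 28 s⁻¹)
    free catalyst + impurity → spent catalyst (k5 = 7.2 × 10⁷ L mol⁻¹ s⁻¹)

* which flask leads in amount of target, in percent of the starting material charged ("all alike" within 1.5 percentage points) (ash / birch / alder / all alike)
* how much target is there at the end, in percent of the starting material charged: ash
* how much target is there at the end, in percent of the starting material charged: birch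
* how much target is there at the end, in percent of the starting material charged: alder

- Fastest rung, birch: free catalyst meets second substrate within 0.0111 s, and catalyst intermediate A, which can go on to target or back, lasts about 0.00842 s. Balancing each intermediate gives half-saturation amounts of 1.43 mM for starting material and 0.161 mM for second substrate.
- At the charges of birch, catalyst intermediate B, the resting state, holds 69.8% of the catalyst in the round, and catalyst intermediate A holds 7.82%.
- Next rung, birch: free catalyst keeps 22.4% of that round, so the time scale of the impurity is about 0.248 s by estimate, far shorter than the 1.0 min of the run.
- Slowest rung, birch: at starting amounts, the working catalyst would need 8.09 min to turn the whole charge. With those starting amounts held through the run, my own reckoning gives 12.4% target in birch. With the recipe and time held, target should scale with the working catalyst.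
- Feeding second substrate lowers the larger term of the competition, so I place alder above birch; feeding starting material lowers the smaller term, the one that leads to target, so I place ash below birch.
- The forecast names alder, with ash 10%, birch 13.7% and alder 18%, on the ground that “Feeding the second substrate gives the starting material a competitor-free early window and so the most target”. Its birch figure stands above mine.
- The simulation puts alder first, with ash 9.91%, birch 13.7% and alder 18.3%. With the impurity step struck out, alder gives 24.4%. Scaling alder by the free catalyst charged over the working catalyst gives 24.3%.
- In the neighbour of alder, the same flask with 0.620 µM of free catalyst, the working catalyst is 0.558 µM, and scaling gives 54.3% target. The computed result is 53.3%.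

(Its constants come from no measurement.)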